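Ring E is opened at its O–C(CH3)2 bond to a prenyl group on C6 and a free phenol on C5; the ring D phenol travels as a benzyl ether (coumarin numbering for rings A and B, ring C the furan, ring D the phenol ring, ring E the dimethyldihydropyran).
The route rests on ring A, whose six carbons carry in fixed order C4a–C4, C5–O, C6–CH2, C7–OMe, C8–H and C8a–O1. A vinylketene–alkyne benzannulation sets this order in one step, forming C8–C8a, C7–C8, C5–C6 and C4a–C5 from a diazoacetyl pyranone (rings B, C, D) and the ynol ether CH3O–C≡C–CH2CH=C(CH3)2.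
The pyranone (ring B) comes from enol lactonisation of an oxalyl side chain placed on the C2 methyl group of a 2-methylbenzofuran-3-carboxylate; the benzofuran (ring C on ring D) comes from a copper-catalysed domino arylation of ethyl acetoacetate with a 1-bromo-2-iodoarene.
Order of ring formation: ring D is bought, then ring C, ring B, ring A and last ring E.

Key step: step 7

Remark: the target has no stereocentre; the sp3 centres in transients 17 and 19 are racemic and disappear within step 7.

Step 1
Reactants: 1 1-(benzyloxy)-3-bromobenzene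
Product: 2 4-(benzyloxy)-2-bromo-1-iodobenzene
Conditions: NIS (1.05 equiv), TFA (0.3 equiv), MeCN, rt
Reagents that add atoms: N-iodosuccinimide, O=C1CCC(=O)N1I
Why: Electrophilic aromatic iodination with acid-activated NIS should go para to the benzyloxy group, the most activated and least hindered position, which puts iodine para to the ether and ortho to bromine as ring D requires.

Step 2
Reactants: 2 4-(benzyloxy)-2-bromo-1-iodobenzene; 3 ethyl acetoacetate
Product: 5 ethyl 6-(benzyloxy)-2-methyl-1-benzofuran-3-carboxylate, via C-arylated keto ester 4 (not isolated)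
Conditions: CuI (10 mol%), K2CO3 (3 equiv), THF, 100 °C (sealed tube)
Reagents that add atoms: none
Why: Copper-catalysed Hurtley-type C-arylation of the acetoacetate at the more reactive C–I bond, then intramolecular Ullmann-type O-arylation of the enol at the neighbouring C–Br bond, is the established domino route from 1-bromo-2-iodoarenes and β-keto esters to 2,3-disubstituted benzofurans and places the ether on C6 of the benzofuran.

Step 3
Reactants: 5 ethyl 6-(benzyloxy)-2-methyl-1-benzofuran-3-carboxylate; 6 di-tert-butyl oxalate
Product: 7 ethyl 6-(benzyloxy)-2-(3-tert-butoxy-2,3-dioxopropyl)-1-benzofuran-3-carboxylate (mainly as its enol)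
Conditions: LiN(i-Pr)2 (2.1 equiv), THF, −78 °C; then 6 (1.5 equiv), −78 to −20 °C; 1 M HCl quench
Reagents that add atoms: none
Why: The C2 methyl group is the vinylogous α-position of the C3 ester, so lateral deprotonation gives a dienolate that undergoes Claisen-type acylation by the hindered oxalate, and the second equivalent of base enolises the keto ester and so blocks a second addition.

Step 4
Reactants: 7 ethyl 6-(benzyloxy)-2-(3-tert-butoxy-2,3-dioxopropyl)-1-benzofuran-3-carboxylate
Product: 9 7-(benzyloxy)-1-oxo-1H-pyrano[4,3-b][1]benzofuran-3-carboxylic acid, via pyranone tert-butyl ester 8 (not isolated)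
Conditions: TsOH·H2O (0.2 equiv), PhMe, reflux (4 Å sieves in the return line)
Reagents that add atoms: none
Why: Acid-catalysed enol lactonisation (6-exo-trig attack of the pyruvate enol on the C3 ethyl ester, as in the classical isocoumarin-3-carboxylate synthesis) closes ring B and the same acid cleaves the tert-butyl ester by loss of isobutene, so no saponification in the presence of the lactone is needed.

Step 5
Reactants: 9 7-(benzyloxy)-1-oxo-1H-pyrano[4,3-b][1]benzofuran-3-carboxylic acid
Product: 11 7-(benzyloxy)-3-(diazoacetyl)-1H-pyrano[4,3-b][1]benzofuran-1-one, via acid chloride 10 (not isolated)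
Conditions: (COCl)2, DMF (cat.), CH2Cl2, 0 °C to rt; evaporate; CH2N2 (3 equiv), Et2O/THF, 0 °C
Reagents that add atoms: diazomethane, C=[N+]=[N-]
Why: Acylation of diazomethane by the acid chloride (first stage of the Arndt–Eistert sequence), with a second equivalent of diazomethane taking up the HCl, is the standard route to aryl diazomethyl ketones, and the lactone and benzyl ether are inert to both reagents at 0 °C.

Step 6
Reactants: 12 chloroacetaldehyde dimethyl acetal; 13 prenyl bromide
Product: 15 1-methoxy-5-methylhex-4-en-1-yne, via sodium methoxyacetylide 14 (not isolated)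
Conditions: NaNH2 (3.0 equiv), liq. NH3, −33 °C; then 13, Et2O, −33 °C; NH4Cl; distillation
Reagents that add atoms: none
Why: Two amide-induced eliminations (methanol, then HCl) and deprotonation turn the chloroacetal into the alkoxyacetylide, whose SN2 alkylation at the primary carbon of prenyl bromide gives the skipped enyne, and because all amide is consumed in making the weakly basic acetylide, base-induced isomerisation of the product is limited.

Step 7
Reactants: 11 7-(benzyloxy)-3-(diazoacetyl)-1H-pyrano[4,3-b][1]benzofuran-1-one; 15 1-methoxy-5-methylhex-4-en-1-yne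
Product: 20 9-(benzyloxy)-1-hydroxy-3-methoxy-2-(3-methylbut-2-en-1-yl)-6H-[1]benzofuro[3,2-c]chromen-6-one (5-hydroxy-7-methoxy-6-prenyl in coumarin numbering), via pyranonyl ketene 16 (not isolated), via cyclobutenone 17 (not isolated), via dienylketene 18 (not isolated), via cyclohexadienone 19 (not isolated)
Conditions: 15 (3 equiv), degassed ClCH2CH2Cl (0.02 M), hν (450 nm LEDs), rt; then 80 °C
Reagents that add atoms: none
Why: Excitation of the diazo ketone expels N2 and triggers Wolff rearrangement, in which the pyranone carbon migrates to the carbene carbon (bond C8–C8a) to give vinylketene 16, whose vinyl unit is the pyranone C=C that becomes C4a=C8a. The polarised ynol ether 15 adds across the ketene C=C in a regioselective (2+2) cycloaddition, its nucleophilic prenyl-bearing carbon bonding to the ketene carbonyl carbon (C5–C6) and its methoxy-bearing carbon to the former diazo carbon (C7–C8), which gives cyclobutenone 17. Four-electron electrocyclic opening of 17 (light or heat) gives dienylketene 18, and ring A closes by thermal six-electron electrocyclisation of the ketene carbon onto the pyranone CH (C4a–C5), after which enolisation of cyclohexadienone 19 gives phenol 20 and restores the pyranone as the coumarin lactone. The closest known reaction is the Danheiser benzannulation in its diazo ketone form, established for alkenyl, aryl and heteroaryl diazomethyl ketones with alkoxy- and siloxyalkynes; the pyranone double bond is less aromatic than the benzene and furan bonds that take part there, so the closure should be easier. No stereocentre is formed, and the regiochemistry needed (OH on C5, prenyl on C6, OMe on C7, H on C8) follows from the ynol ether polarity in the (2+2) step, while the electrocyclisation has only one terminus available, the pyranone CH. The step also needs the ketene path to outrun inverse-demand Diels–Alder addition of 15 to the pyranone and photoreactions of the lactone chromophores; photolysis at room temperature with 450 nm light, absorbed only in the diazo ketone n–π* band, and the fact that the pyranone diene includes the furan C2–C3 bond of the benzofuran should secure this.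

Step 8
Reactants: 20 9-(benzyloxy)-1-hydroxy-3-methoxy-2-(3-methylbut-2-en-1-yl)-6H-[1]benzofuro[3,2-c]chromen-6-one
Product: 21 benzyl ether of the target (ring E closed: 2,2-dimethyl-3,4-dihydro-2H-pyran fused through O on C5 and CH2 on C6; OMe on C7; benzyloxy on ring D)
Conditions: TsOH·H2O (0.1 equiv), PhMe, 80 °C
Reagents that add atoms: none
Why: Acid-catalysed Markovnikov hydroalkoxylation of the prenyl alkene, in which the tertiary cation is trapped by the only free hydroxyl (C5–OH, ortho to the side chain) in a 6-endo closure, is the standard conversion of ortho-prenylphenols into 2,2-dimethylchromans and creates no stereocentre.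

Step 9
Reactants: 21 benzyl ether of the target
Product: 22 CNP0304440.0 (target)
Conditions: H2 (1 atm), 10% Pd/C, THF–EtOAc, rt
Reagents that add atoms: none
Why: Hydrogenolysis of the benzyl aryl ether over Pd/C frees the ring D phenol, while the coumarin lactone, the furan ring and the methyl and chroman ethers are not reduced at one atmosphere and room temperature.

Compound list
1 | 1-(benzyloxy)-3-bromobenzene | Brc1cccc(OCc2ccccc2)c1 | starting material
2 | 4-(benzyloxy)-2-bromo-1-iodobenzene | Ic1ccc(OCc2ccccc2)cc1Br | intermediate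
3 | ethyl acetoacetate | CCOC(=O)CC(C)=O | starting material
4 | ethyl 2-[4-(benzyloxy)-2-bromophenyl]-3-oxobutanoate (C-arylated keto ester) | CCOC(=O)C(C(C)=O)c1ccc(OCc2ccccc2)cc1Br | intermediate (not isolated)
5 | ethyl 6-(benzyloxy)-2-methyl-1-benzofuran-3-carboxylate | CCOC(=O)c1c(C)oc2cc(OCc3ccccc3)ccc12 | intermediate
6 | di-tert-butyl oxalate | CC(C)(C)OC(=O)C(=O)OC(C)(C)C | starting material
7 | ethyl 6-(benzyloxy)-2-(3-tert-butoxy-2,3-dioxopropyl)-1-benzofuran-3-carboxylate | CCOC(=O)c1c(CC(=O)C(=O)OC(C)(C)C)oc2cc(OCc3ccccc3)ccc12 | intermediate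
8 | tert-butyl 7-(benzyloxy)-1-oxo-1H-pyrano[4,3-b][1]benzofuran-3-carboxylate (pyranone tert-butyl ester) | CC(C)(C)OC(=O)c1cc2oc3cc(OCc4ccccc4)ccc3c2c(=O)o1 | intermediate (not isolated)
9 | 7-(benzyloxy)-1-oxo-1H-pyrano[4,3-b][1]benzofuran-3-carboxylic acid | OC(=O)c1cc2oc3cc(OCc4ccccc4)ccc3c2c(=O)o1 | intermediate
10 | 7-(benzyloxy)-1-oxo-1H-pyrano[4,3-b][1]benzofuran-3-carbonyl chloride (acid chloride) | ClC(=O)c1cc2oc3cc(OCc4ccccc4)ccc3c2c(=O)o1 | intermediate (not isolated)
11 | 7-(benzyloxy)-3-(diazoacetyl)-1H-pyrano[4,3-b][1]benzofuran-1-one | [N-]=[N+]=CC(=O)c1cc2oc3cc(OCc4ccccc4)ccc3c2c(=O)o1 | intermediate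
12 | chloroacetaldehyde dimethyl acetal (2-chloro-1,1-dimethoxyethane) | COC(CCl)OC | starting material
13 | prenyl bromide (1-bromo-3-methylbut-2-ene) | CC(C)=CCBr | starting material
14 | sodium methoxyacetylide | COC#[C-].[Na+] | intermediate (not isolated)
15 | 1-methoxy-5-methylhex-4-en-1-yne | COC#CCC=C(C)C | intermediate
16 | 7-(benzyloxy)-3-(2-oxoethenyl)-1H-pyrano[4,3-b][1]benzofuran-1-one (pyranonyl ketene) | O=C=Cc1cc2oc3cc(OCc4ccccc4)ccc3c2c(=O)o1 | intermediate (not isolated)
17 | 7-(benzyloxy)-3-[2-methoxy-3-(3-methylbut-2-en-1-yl)-4-oxocyclobut-2-en-1-yl]-1H-pyrano[4,3-b][1]benzofuran-1-one (cyclobutenone, racemic) | COC1=C(CC=C(C)C)C(=O)C1c1cc2oc3cc(OCc4ccccc4)ccc3c2c(=O)o1 | intermediate (not isolated)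
18 | 7-(benzyloxy)-3-[2-methoxy-6-methyl-3-(oxomethylidene)hepta-1,5-dien-1-yl]-1H-pyrano[4,3-b][1]benzofuran-1-one (dienylketene; ketene carbon and pyranone cis on the enol ether double bond) | O=C=C(CC=C(C)C)/C(OC)=C\c1cc2oc3cc(OCc4ccccc4)ccc3c2c(=O)o1 | intermediate (not isolated)
19 | 9-(benzyloxy)-3-methoxy-2-(3-methylbut-2-en-1-yl)-[1]benzofuro[3,2-c]chromene-1,6(11bH)-dione (cyclohexadienone, racemic) | COC1=C(CC=C(C)C)C(=O)C2C(=C1)OC(=O)c1c2oc2cc(OCc3ccccc3)ccc12 | intermediate (not isolated)
20 | 9-(benzyloxy)-1-hydroxy-3-methoxy-2-(3-methylbut-2-en-1-yl)-6H-[1]benzofuro[3,2-c]chromen-6-one | COc1cc2oc(=O)c3c4ccc(OCc5ccccc5)cc4oc3c2c(O)c1CC=C(C)C | intermediate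
21 | benzyl ether of the target (coumestan with the 2,2-dimethyldihydropyran ring E on C5–O/C6, OMe on C7, benzyloxy on ring D) | COc1cc2oc(=O)c3c4ccc(OCc5ccccc5)cc4oc3c2c2c1CCC(C)(C)O2 | intermediate
22 | CNP0304440.0 | COc1cc2oc(=O)c3c4ccc(O)cc4oc3c2c2c1CCC(C)(C)O2 | target

Total step count: 9. Longest linear sequence: 8 steps (1, 2, 3, 4, 5, 7, 8, 9); step 6 is the one-step side branch to the alkyne.

Steps most likely to fail

Step 7. The photogenerated ketene may be diverted before it meets the alkyne (acylation of the phenol product, dimerisation), the ynol ether may add to the electron-poor pyranone, or the sequence may stall at the cyclobutenone if the electrocyclisation onto the pyranone double bond is slow. The fallback takes ring A from a preformed aromatic and closes ring B last by lactonisation; it sets out from 2 and returns at 21, so step 8 is not needed. Commercial 2',6'-dihydroxy-4'-methoxyacetophenone is condensed with isoprene over Amberlyst-15 to give 1-(7-hydroxy-5-methoxy-2,2-dimethyl-3,4-dihydro-2H-chromen-8-yl)ethanone F1. Because this phenol is symmetrical, both C–H sites and both hydroxyls are equivalent, so ring E and the methoxy group are placed without a regiochemical choice. Protection of the remaining phenol with MOMCl and i-Pr2NEt gives 1-[5-methoxy-7-(methoxymethoxy)-2,2-dimethyl-3,4-dihydro-2H-chromen-8-yl]ethanone F2. Claisen condensation with diethyl carbonate and NaH gives ethyl 3-[5-methoxy-7-(methoxymethoxy)-2,2-dimethyl-3,4-dihydro-2H-chromen-8-yl]-3-oxopropanoate F3. Coupling of F3 with 2 under the CuI/K2CO3 conditions of step 2 gives ethyl 6-(benzyloxy)-2-[5-methoxy-7-(methoxymethoxy)-2,2-dimethyl-3,4-dihydro-2H-chromen-8-yl]-1-benzofuran-3-carboxylate F4. HCl in methanol then removes the MOM group and the freed phenol lactonises onto the C3 ester to give 21.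

Step 5. Diazomethane may add as a 1,3-dipole to the acyl-activated pyranone double bond instead of being acylated, or the sparingly soluble acid may be converted incompletely. The fallback avoids diazomethane; it sets out from 9 (through its chloride 10, made as in step 5) and returns at 11. Negishi acylation of 10 with MeZnCl and catalytic Pd(PPh3)4 in THF gives 3-acetyl-7-(benzyloxy)-1H-pyrano[4,3-b][1]benzofuran-1-one F5. Its kinetic enolate (LiN(SiMe3)2, THF, −78 °C) is trifluoroacetylated with CF3CO2CH2CF3 to 7-(benzyloxy)-3-(4,4,4-trifluoro-3-oxobutanoyl)-1H-pyrano[4,3-b][1]benzofuran-1-one F6, which is not isolated. Detrifluoroacetylative diazo transfer with methanesulfonyl azide, Et3N and one equivalent of water in MeCN then gives 11.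

Step 3. Lateral deprotonation of the weakly acidic methyl group may be incomplete, or the dienolate may be lost to self-condensation with the C3 ester before it is acylated. The fallback makes the reacting carbon a much more acidic arylacetate methylene; it sets out from 2 and returns at 9. Coupling of 2 with commercial di-tert-butyl 3-oxopentanedioate under the CuI/K2CO3 conditions of step 2 gives tert-butyl 6-(benzyloxy)-2-(2-tert-butoxy-2-oxoethyl)-1-benzofuran-3-carboxylate F7. Claisen condensation of F7 with 6 (NaH, THF) gives di-tert-butyl 2-[6-(benzyloxy)-3-(tert-butoxycarbonyl)-1-benzofuran-2-yl]-3-oxobutanedioate F8. TsOH in refluxing toluene removes the three tert-butyl groups, the β-keto acid loses CO2, and the pyruvic enol closes onto the C3 acid with loss of water to give 9, as in the classical oxalyl-homophthalate route to isocoumarin-3-carboxylic acids.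

Further compounds
F1 | step 7 | 1-(7-hydroxy-5-methoxy-2,2-dimethyl-3,4-dihydro-2H-chromen-8-yl)ethanone | CC(=O)c1c(O)cc(OC)c2CCC(C)(C)Oc12
F2 | step 7 | 1-[5-methoxy-7-(methoxymethoxy)-2,2-dimethyl-3,4-dihydro-2H-chromen-8-yl]ethanone | CC(=O)c1c(OCOC)cc(OC)c2CCC(C)(C)Oc12
F3 | step 7 | ethyl 3-[5-methoxy-7-(methoxymethoxy)-2,2-dimethyl-3,4-dihydro-2H-chromen-8-yl]-3-oxopropanoate | CCOC(=O)CC(=O)c1c(OCOC)cc(OC)c2CCC(C)(C)Oc12
F4 | step 7 | ethyl 6-(benzyloxy)-2-[5-methoxy-7-(methoxymethoxy)-2,2-dimethyl-3,4-dihydro-2H-chromen-8-yl]-1-benzofuran-3-carboxylate | CCOC(=O)c1c(-c2c(OCOC)cc(OC)c3CCC(C)(C)Oc23)oc2cc(OCc3ccccc3)ccc12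
F5 | step 5 | 3-acetyl-7-(benzyloxy)-1H-pyrano[4,3-b][1]benzofuran-1-one | CC(=O)c1cc2oc3cc(OCc4ccccc4)ccc3c2c(=O)o1
F6 | step 5 | 7-(benzyloxy)-3-(4,4,4-trifluoro-3-oxobutanoyl)-1H-pyrano[4,3-b][1]benzofuran-1-one | O=C(CC(=O)C(F)(F)F)c1cc2oc3cc(OCc4ccccc4)ccc3c2c(=O)o1
F7 | step 3 | tert-butyl 6-(benzyloxy)-2-(2-tert-butoxy-2-oxoethyl)-1-benzofuran-3-carboxylate | CC(C)(C)OC(=O)Cc1oc2cc(OCc3ccccc3)ccc2c1C(=O)OC(C)(C)C
F8 | step 3 | di-tert-butyl 2-[6-(benzyloxy)-3-(tert-butoxycarbonyl)-1-benzofuran-2-yl]-3-oxobutanedioate | CC(C)(C)OC(=O)C(=O)C(C(=O)OC(C)(C)C)c1oc2cc(OCc3ccccc3)ccc2c1C(=O)OC(C)(C)C
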